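The interflavanyl C4–C6 bond divides the dimer into two benzyl-protected 2,3-cis flavans made from one chiral aldehyde. Everything rests on the aryl ether bond O1–C8a of ring C in the lower unit. C8a, the ring A carbon between C4a and the oxygenated C8, is carried as an aryl bromide. The C2 hydroxyl of an open-chain all-syn 1,3-diarylpropane-1,2,3-triol derivative closes the pyran by copper-catalysed O-arylation. No bond to C2, C3 or C4 is broken, so the acyclic syn,syn array (syn-aldol, then chelation-controlled aryl addition) becomes the 2,3-cis-3,4-trans chroman directly. The same closure furnishes the upper unit, joined through its C4 cation.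

Key step: step 8

Remark on the chemistry: flavan numbering (O1, C2–C4, C4a, C5–C8, C8a) is used for both halves. The "upper unit" is the flavan-3-ol carrying the 4-hydroxyphenyl group and the "lower unit" is the flavan-3,4-diol. The SMILES is read as upper (2R,3R,4S) and lower (2R,3R,4S), i.e. 2,3-cis-3,4-trans in both units, with the upper C4 bonded to the lower C6.

**Step 1**
Reactants: 1 2-bromo-3-hydroxy-4-methoxybenzaldehyde
Product: 2 2-bromo-3,4-dihydroxybenzaldehyde
Conditions: BBr3, CH2Cl2, −78 °C to rt; then H2O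
Reagents that add atoms: none
Why: Lewis-acid cleavage of the aryl methyl ether (BBr3 demethylation) frees the catechol, so that both ring A oxygens can be carried as hydrogenolysable benzyl ethers.

**Step 2**
Reactants: 2 2-bromo-3,4-dihydroxybenzaldehyde
Product: 3 3,4-bis(benzyloxy)-2-bromobenzaldehyde
Conditions: BnBr, K2CO3, DMF, 60 °C
Reagents that add atoms: benzyl bromide, BrCc1ccccc1
Why: Williamson ether synthesis on both phenols gives the ring A building block whose bromine sits on the future C8a and whose formyl carbon becomes C4.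

**Step 3**
Reactants: 4 (R)-4-benzyl-1,3-thiazolidine-2-thione; 5 (benzyloxy)acetyl chloride
Product: 6 (R)-4-benzyl-3-[(benzyloxy)acetyl]-1,3-thiazolidine-2-thione
Conditions: Et3N, DMAP (cat.), CH2Cl2, 0 °C to rt
Reagents that add atoms: none
Why: N-acylation of the thiazolidinethione gives the chiral glycolate equivalent that supplies C3 together with its benzyl-protected oxygen.

**Step 4**
Reactants: 6 (R)-4-benzyl-3-[(benzyloxy)acetyl]-1,3-thiazolidine-2-thione; 3 3,4-bis(benzyloxy)-2-bromobenzaldehyde
Product: 8 (2R,3S)-syn-aldol adduct, via trichlorotitanium Z-enolate 7 (not isolated)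
Conditions: TiCl4, i-Pr2NEt, N-methyl-2-pyrrolidone, CH2Cl2, −78 °C; then 3, −78 to 0 °C; aq NH4Cl
Reagents that add atoms: none
Why: Titanium-mediated Evans-type syn-aldol addition, in which the Z-enolate 7 reacts through a non-chelated Zimmerman–Traxler chair with one face shielded by the (R)-benzyl group of the auxiliary, should set the (2R,3S) syn array that becomes C3 and C4 of both flavan units.

**Step 5**
Reactants: 8 (2R,3S)-syn-aldol adduct
Product: 9 silyl ether of 8 (3-O-tert-butyldimethylsilyl)
Conditions: t-BuMe2SiOSO2CF3, 2,6-lutidine, CH2Cl2, −78 to 0 °C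
Reagents that add atoms: tert-butyldimethylsilyl trifluoromethanesulfonate, CC(C)(C)[Si](C)(C)OS(=O)(=O)C(F)(F)F
Why: Silylation of the benzylic hydroxyl blocks retro-aldol cleavage and gives a C4 oxygen that neither chelates magnesium in step 7 or 9 nor acts as a nucleophile in step 12.

**Step 6**
Reactants: 9 silyl ether of 8
Product: 10 (2R,3S)-2-(benzyloxy)-3-[3,4-bis(benzyloxy)-2-bromophenyl]-3-[(tert-butyldimethylsilyl)oxy]propanal
Conditions: i-Bu2AlH, CH2Cl2, −78 °C; aq potassium sodium tartrate; used at once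
Reagents that add atoms: none
Why: Reductive cleavage of the N-acylthiazolidinethione by i-Bu2AlH stops at the aldehyde because the tetrahedral aluminium adduct only collapses on work-up, and cold handling should keep the α-stereocentre intact.

**Step 7**
Reactants: 11 1,2-bis(benzyloxy)-4-bromobenzene; 10 aldehyde
Product: 13 (1R,2S,3S)-2-(benzyloxy)-1-[3,4-bis(benzyloxy)phenyl]-3-[3,4-bis(benzyloxy)-2-bromophenyl]-3-[(tert-butyldimethylsilyl)oxy]propan-1-ol, via aryl Grignard reagent 12 (not isolated)
Conditions: Mg, THF, rt; then 10 precomplexed with MgBr2·OEt2, CH2Cl2, −78 °C; aq NH4Cl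
Reagents that add atoms: none
Why: Grignard addition under Cram chelate control, with magnesium bridging the aldehyde oxygen and the α-benzyloxy group (the β-silyloxy group does not chelate), should deliver the aryl group to the face away from the C3 side chain and give the 1,2-syn alcohol, the future (2R) centre of the lower unit.

**Step 8**
Reactants: 13 all-syn bromo alcohol
Product: 14 (2R,3S,4S)-3,7,8-tris(benzyloxy)-2-[3,4-bis(benzyloxy)phenyl]-4-[(tert-butyldimethylsilyl)oxy]chromane (protected lower unit, 2,3-cis-3,4-trans)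
Conditions: CuI (20 mol%), 3,4,7,8-tetramethyl-1,10-phenanthroline (40 mol%), Cs2CO3, degassed toluene, 110 °C
Reagents that add atoms: none
Why: Intramolecular Ullmann-type C–O coupling: the C2 alkoxide binds monovalent copper, the metal activates the C8a–Br bond, and C–O reductive elimination from the resulting trivalent aryl copper alkoxide forms the O1–C8a bond. The closest known reaction type is the copper/phenanthroline-catalysed etherification of aryl bromides with secondary alcohols, which is established in its intramolecular form for chromans. Ring C is closed as a six-membered ring by attack of the side-chain oxygen on the arene carbon C8a, with bromide as the leaving group. No stereocentre is formed or touched, because no bond to C2, C3 or C4 is broken, so the all-syn triad of 13 is carried unchanged into the 2,3-cis-3,4-trans chroman; closures through O1–C2 reach this pattern only with inversion or with loss of control at the benzylic C2. The selectivity needed is that only the C2 oxygen is arylated: O3 is a benzyl ether, O4 is silylated and could only close a four-membered ring, and a possible 1,3-silyl shift between O4 and O2 is harmless because only the C2 alkoxide can cyclise.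

**Step 9**
Reactants: 15 1-(benzyloxy)-4-bromobenzene; 10 aldehyde
Product: 17 (1R,2S,3S)-2-(benzyloxy)-1-[4-(benzyloxy)phenyl]-3-[3,4-bis(benzyloxy)-2-bromophenyl]-3-[(tert-butyldimethylsilyl)oxy]propan-1-ol, via aryl Grignard reagent 16 (not isolated)
Conditions: Mg, THF, rt; then 10 precomplexed with MgBr2·OEt2, CH2Cl2, −78 °C; aq NH4Cl
Reagents that add atoms: none
Why: The same chelation-controlled Grignard addition as in step 7 should set the 1,2-syn alcohol that becomes the (2R) centre of the upper unit.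

**Step 10**
Reactants: 17 all-syn bromo alcohol of the upper unit
Product: 18 (2R,3S,4S)-3,7,8-tris(benzyloxy)-2-[4-(benzyloxy)phenyl]-4-[(tert-butyldimethylsilyl)oxy]chromane
Conditions: CuI (20 mol%), 3,4,7,8-tetramethyl-1,10-phenanthroline (40 mol%), Cs2CO3, degassed toluene, 110 °C
Reagents that add atoms: none
Why: The same intramolecular Ullmann-type O-arylation closes ring C of the upper unit with retention of all centres, giving the 2,3-cis flavan with a latent leaving group at C4.

**Step 11**
Reactants: 18 protected upper flavan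
Product: 19 (2R,3S,4S)-4-(benzylsulfanyl)-3,7,8-tris(benzyloxy)-2-[4-(benzyloxy)phenyl]chromane (3,4-trans)
Conditions: BnSH (5 equiv), BF3·OEt2 (cat.), CH2Cl2, −78 to −30 °C
Reagents that add atoms: phenylmethanethiol, SCc1ccccc1
Why: Lewis-acid-mediated SN1 thiolysis, in which the 4-silyloxy group ionises to the C4 cation stabilised by O1 and the 7-benzyloxy group and the thiol adds anti to the 3-benzyloxy group, should give the 3,4-trans thioether, a soft leaving group that can be addressed in the presence of the 4-silyloxy group of 14.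

**Step 12**
Reactants: 19 upper 4-thioether; 14 protected lower unit
Product: 20 nona-O-benzyl (4β→6) dimer with the lower C4 oxygen silylated
Conditions: AgOSO2CF3, 2,6-di-tert-butyl-4-methylpyridine, 4 Å molecular sieves, CH2Cl2, −40 to 0 °C; 14 in excess (2.5 equiv, remainder recovered)
Reagents that add atoms: none
Why: Friedel–Crafts alkylation by thiophilic activation, in which the silver salt abstracts the thiolate and C6 of 14 (para to O1 and ortho to the 7-benzyloxy group, whereas C5 is only para to the twisted 8-benzyloxy group and crowded by C4) attacks the C4 cation anti to the 3-benzyloxy group, should set the upper C4 centre 3,4-trans, while the hindered base keeps the medium non-acidic so the lower 4-silyloxy group is not ionised.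

**Step 13**
Reactants: 20 silylated dimer
Product: 21 nona-O-benzyl dimer with free lower 4-hydroxyl
Conditions: Bu4NF, AcOH, THF, 0 °C to rt
Reagents that add atoms: none
Why: Fluoride-mediated Si–O cleavage under acetic acid buffering frees the lower 4-hydroxyl without an acidic step that could ionise this benzylic position.

**Step 14**
Reactants: 21 nona-O-benzyl dimer
Product: 22 CNP0275688.1
Conditions: H2 (1 atm), Pd(OH)2/C, THF/MeOH, rt; filtration under argon
Reagents that add atoms: none
Why: Catalytic hydrogenolysis under neutral conditions should cleave the seven aryl benzyl ethers and the two secondary benzyl ethers, while the interflavanyl bond and the free benzylic 4-hydroxyl are expected to survive in the absence of acid.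

**Compound list**

1 | 2-bromo-3-hydroxy-4-methoxybenzaldehyde | O=Cc1ccc(OC)c(O)c1Br | starting material
2 | 2-bromo-3,4-dihydroxybenzaldehyde | O=Cc1ccc(O)c(O)c1Br | intermediate
3 | 3,4-bis(benzyloxy)-2-bromobenzaldehyde | O=Cc1ccc(OCc2ccccc2)c(OCc2ccccc2)c1Br | intermediate
4 | (R)-4-benzyl-1,3-thiazolidine-2-thione | S=C1N[C@H](Cc2ccccc2)CS1 | starting material
5 | (benzyloxy)acetyl chloride | O=C(Cl)COCc1ccccc1 | starting material
6 | (R)-4-benzyl-3-[(benzyloxy)acetyl]-1,3-thiazolidine-2-thione | O=C(COCc1ccccc1)N1[C@H](Cc2ccccc2)CSC1=S | intermediate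
7 | trichlorotitanium (Z)-enolate of 6 | Cl[Ti](Cl)(Cl)O/C(=C\OCc1ccccc1)N1[C@H](Cc2ccccc2)CSC1=S | intermediate (not isolated)
8 | (R)-4-benzyl-3-[(2R,3S)-2-(benzyloxy)-3-[3,4-bis(benzyloxy)-2-bromophenyl]-3-hydroxypropanoyl]-1,3-thiazolidine-2-thione (syn-aldol) | O=C(N1[C@H](Cc2ccccc2)CSC1=S)[C@H](OCc1ccccc1)[C@@H](O)c1ccc(OCc2ccccc2)c(OCc2ccccc2)c1Br | intermediate
9 | (R)-4-benzyl-3-[(2R,3S)-2-(benzyloxy)-3-[3,4-bis(benzyloxy)-2-bromophenyl]-3-[(tert-butyldimethylsilyl)oxy]propanoyl]-1,3-thiazolidine-2-thione | O=C(N1[C@H](Cc2ccccc2)CSC1=S)[C@H](OCc1ccccc1)[C@@H](O[Si](C)(C)C(C)(C)C)c1ccc(OCc2ccccc2)c(OCc2ccccc2)c1Br | intermediate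
10 | (2R,3S)-2-(benzyloxy)-3-[3,4-bis(benzyloxy)-2-bromophenyl]-3-[(tert-butyldimethylsilyl)oxy]propanal | O=C[C@H](OCc1ccccc1)[C@@H](O[Si](C)(C)C(C)(C)C)c1ccc(OCc2ccccc2)c(OCc2ccccc2)c1Br | intermediate
11 | 1,2-bis(benzyloxy)-4-bromobenzene | Brc1ccc(OCc2ccccc2)c(OCc2ccccc2)c1 | starting material
12 | [3,4-bis(benzyloxy)phenyl]magnesium bromide | Br[Mg]c1ccc(OCc2ccccc2)c(OCc2ccccc2)c1 | intermediate (not isolated)
13 | (1R,2S,3S)-2-(benzyloxy)-1-[3,4-bis(benzyloxy)phenyl]-3-[3,4-bis(benzyloxy)-2-bromophenyl]-3-[(tert-butyldimethylsilyl)oxy]propan-1-ol (all-syn) | O[C@H](c1ccc(OCc2ccccc2)c(OCc2ccccc2)c1)[C@H](OCc1ccccc1)[C@@H](O[Si](C)(C)C(C)(C)C)c1ccc(OCc2ccccc2)c(OCc2ccccc2)c1Br | intermediate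
14 | (2R,3S,4S)-3,7,8-tris(benzyloxy)-2-[3,4-bis(benzyloxy)phenyl]-4-[(tert-butyldimethylsilyl)oxy]chromane (2,3-cis-3,4-trans) | c1cc2c(c(OCc3ccccc3)c1OCc1ccccc1)O[C@H](c1ccc(OCc3ccccc3)c(OCc3ccccc3)c1)[C@H](OCc1ccccc1)[C@H]2O[Si](C)(C)C(C)(C)C | intermediate
15 | 1-(benzyloxy)-4-bromobenzene | Brc1ccc(OCc2ccccc2)cc1 | starting material
16 | [4-(benzyloxy)phenyl]magnesium bromide | Br[Mg]c1ccc(OCc2ccccc2)cc1 | intermediate (not isolated)
17 | (1R,2S,3S)-2-(benzyloxy)-1-[4-(benzyloxy)phenyl]-3-[3,4-bis(benzyloxy)-2-bromophenyl]-3-[(tert-butyldimethylsilyl)oxy]propan-1-ol (all-syn) | O[C@H](c1ccc(OCc2ccccc2)cc1)[C@H](OCc1ccccc1)[C@@H](O[Si](C)(C)C(C)(C)C)c1ccc(OCc2ccccc2)c(OCc2ccccc2)c1Br | intermediate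
18 | (2R,3S,4S)-3,7,8-tris(benzyloxy)-2-[4-(benzyloxy)phenyl]-4-[(tert-butyldimethylsilyl)oxy]chromane (2,3-cis-3,4-trans) | c1cc2c(c(OCc3ccccc3)c1OCc1ccccc1)O[C@H](c1ccc(OCc3ccccc3)cc1)[C@H](OCc1ccccc1)[C@H]2O[Si](C)(C)C(C)(C)C | intermediate
19 | (2R,3S,4S)-4-(benzylsulfanyl)-3,7,8-tris(benzyloxy)-2-[4-(benzyloxy)phenyl]chromane (2,3-cis-3,4-trans) | c1cc2c(c(OCc3ccccc3)c1OCc1ccccc1)O[C@H](c1ccc(OCc3ccccc3)cc1)[C@H](OCc1ccccc1)[C@H]2SCc1ccccc1 | intermediate
20 | nona-O-benzyl dimer, lower 4-O-tert-butyldimethylsilyl: C6 of 14 bonded to C4 of the upper 3,7,8-tris(benzyloxy)-2-[4-(benzyloxy)phenyl]chroman-4-yl unit, trans to its 3-benzyloxy group | c6ccccc6COc1ccc([C@H]2Oc3c(ccc(OCc6ccccc6)c3OCc6ccccc6)[C@H](c3cc4c(c(OCc6ccccc6)c3OCc6ccccc6)O[C@H](c3ccc(OCc6ccccc6)c(OCc6ccccc6)c3)[C@H](OCc6ccccc6)[C@H]4O[Si](C)(C)C(C)(C)C)[C@H]2OCc6ccccc6)cc1 | intermediate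
21 | nona-O-benzyl dimer with free lower 4-hydroxyl (desilylated 20) | c6ccccc6COc1ccc([C@H]2Oc3c(ccc(OCc6ccccc6)c3OCc6ccccc6)[C@H](c3cc4c(c(OCc6ccccc6)c3OCc6ccccc6)O[C@H](c3ccc(OCc6ccccc6)c(OCc6ccccc6)c3)[C@H](OCc6ccccc6)[C@H]4O)[C@H]2OCc6ccccc6)cc1 | intermediate
22 | CNP0275688.1, (2R,3R,4S)-2-(3,4-dihydroxyphenyl)-6-[(2R,3R,4S)-3,7,8-trihydroxy-2-(4-hydroxyphenyl)chroman-4-yl]chromane-3,4,7,8-tetrol | Oc1ccc([C@H]2Oc3c(ccc(O)c3O)[C@H](c3cc4c(c(O)c3O)O[C@H](c3ccc(O)c(O)c3)[C@H](O)[C@H]4O)[C@H]2O)cc1 | target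

**Count and risks**

Total step count: 14. Longest linear sequence: 11 steps (1 → 2 → 3 → 8 → 9 → 10 → 17 → 18 → 19 → 20 → 21 → 22; steps 1, 2, 4, 5, 6, 9, 10, 11, 12, 13, 14).

The three steps most likely to fail:

Step 12 (interflavanyl coupling). The C4 cation may alkylate ring A of a second molecule of 19 (self-condensation) or attack C5 of 14, leading to oligomers and regioisomers. The fallback is halogen capping of the electrophilic unit. It sets out from 18: bromination with N-bromosuccinimide (CH2Cl2, −78 to 0 °C) at C6, the most nucleophilic arene position, would give the 6-bromo silyl ether F1. Thiolysis as in step 11 would give the 6-bromo thioether F2. Coupling with 14 as in step 12, now with no free C6 on the electrophile, would give the bromo dimer F3. Bromine–lithium exchange (n-BuLi, THF, −78 °C) followed by protonation with MeOH comes back to the route at 20.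

Step 8 (key ring closure). Activation of the doubly ortho-substituted, electron-rich C8a–Br bond may be slow, so that hydrodebromination or oxidation of the benzylic alkoxide competes. The fallback inverts the polarity at C8a. It sets out from 13: Miyaura borylation (B2pin2, PdCl2(dppf), KOAc, dioxane, 90 °C) would give the pinacol boronate F4. An intramolecular Chan–Lam etherification (Cu(OAc)2 cat., DMAP, O2, 4 Å molecular sieves, CH2Cl2, rt), in which the aryl group is transferred from boron to divalent copper, would form the same O1–C8a bond and come back to the route at 14.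

Step 14 (global hydrogenolysis). The free benzylic C4 hydroxyl of the lower unit may be lost by over-reduction during the slower cleavage of the two secondary benzyl ethers. The fallback reverses the order of the last two operations. It sets out from 20: hydrogenolysis with the C4 oxygen still silylated (H2, Pd(OH)2/C, EtOAc/THF, rt) would give the 4-O-silyl nonaol F5. Buffered fluoride (Bu4NF, AcOH, THF, under argon) then comes back to the route at 22.

**Further compounds**

F1 | step 12 | (2R,3S,4S)-6-bromo-3,7,8-tris(benzyloxy)-2-[4-(benzyloxy)phenyl]-4-[(tert-butyldimethylsilyl)oxy]chromane | Brc1cc2c(c(OCc3ccccc3)c1OCc1ccccc1)O[C@H](c1ccc(OCc3ccccc3)cc1)[C@H](OCc1ccccc1)[C@H]2O[Si](C)(C)C(C)(C)C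
F2 | step 12 | (2R,3S,4S)-4-(benzylsulfanyl)-6-bromo-3,7,8-tris(benzyloxy)-2-[4-(benzyloxy)phenyl]chromane | Brc1cc2c(c(OCc3ccccc3)c1OCc1ccccc1)O[C@H](c1ccc(OCc3ccccc3)cc1)[C@H](OCc1ccccc1)[C@H]2SCc1ccccc1
F3 | step 12 | 6-bromo (upper unit) derivative of dimer 20 | c6ccccc6COc1ccc([C@H]2Oc3c(cc(Br)c(OCc6ccccc6)c3OCc6ccccc6)[C@H](c3cc4c(c(OCc6ccccc6)c3OCc6ccccc6)O[C@H](c3ccc(OCc6ccccc6)c(OCc6ccccc6)c3)[C@H](OCc6ccccc6)[C@H]4O[Si](C)(C)C(C)(C)C)[C@H]2OCc6ccccc6)cc1
F4 | step 8 | pinacol boronate of 13 (Bpin in place of Br at C8a) | O[C@H](c1ccc(OCc2ccccc2)c(OCc2ccccc2)c1)[C@H](OCc1ccccc1)[C@@H](O[Si](C)(C)C(C)(C)C)c1ccc(OCc2ccccc2)c(OCc2ccccc2)c1B1OC(C)(C)C(C)(C)O1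
F5 | step 14 | lower-unit 4-O-tert-butyldimethylsilyl ether of 22 | Oc1ccc([C@H]2Oc3c(ccc(O)c3O)[C@H](c3cc4c(c(O)c3O)O[C@H](c3ccc(O)c(O)c3)[C@H](O)[C@H]4O[Si](C)(C)C(C)(C)C)[C@H]2O)cc1
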